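Ring B is built last, from an open chain. The key step exploits the 1,3,5-pattern of ring B: its hydroxyls at C1 and C3 and its alkyl chain at C5 map onto the C3 and C5 carbonyls and the C7 ketone of a 3,5,7-trioxo acid, whose C2–C7 span supplies all six ring carbons. One buffered aldol condensation joins C2 to C7, closes ring B and aromatizes it; the C1 carboxyl, which activates C2 and steers the closure, is shed afterwards. The precursor is (E)-21-aryl-3,5,7-trioxohenicos-13-enoic acid with ring A as its MOM ether, made by Julia–Kocienski olefination, diketone dianion acylation and trianion carboxylation.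

Key step: step 11

Remark: acid 18 is a β-keto acid and is carried into step 11 as the cold crude extract, without storage.

Step 1
Reactants: 1 3-hydroxy-5-methoxybenzaldehyde
Product: 2 3-methoxy-5-(methoxymethoxy)benzaldehyde
Conditions: MOMCl, i-Pr2NEt, CH2Cl2, 0 °C to rt
Reagents that add atoms: chloromethyl methyl ether, COCCl
Why: Williamson-type O-alkylation of the phenol by the reactive α-chloro ether installs a base-stable acetal that should survive the ylide, amide-base and polyanion steps, while the aldehyde is untouched.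

Step 2
Reactants: 3 7-bromoheptan-1-ol
Product: 4 (7-hydroxyheptyl)triphenylphosphonium bromide
Conditions: PPh3, MeCN, reflux
Reagents that add atoms: triphenylphosphine, c1ccc(cc1)P(c1ccccc1)c1ccccc1
Why: SN2 quaternization of the phosphine by an unhindered primary bromide needs no protection of the remote hydroxyl.

Step 3
Reactants: 4 (7-hydroxyheptyl)triphenylphosphonium bromide; 2 3-methoxy-5-(methoxymethoxy)benzaldehyde
Product: 6 8-[3-methoxy-5-(methoxymethoxy)phenyl]oct-7-en-1-ol as an E/Z mixture, via ylide alkoxide 5 (not isolated)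
Conditions: NaN(SiMe3)2 (2.1 equiv), THF, 0 °C; then 2, 0 °C to rt; H2O
Reagents that add atoms: none
Why: Wittig olefination with the non-stabilized ylide, generated beside a spectator alkoxide by two equivalents of base, joins the chain to the benzylic carbon of ring A, and the alkene geometry is immaterial because step 4 saturates it.

Step 4
Reactants: 6 8-[3-methoxy-5-(methoxymethoxy)phenyl]oct-7-en-1-ol
Product: 7 8-[3-methoxy-5-(methoxymethoxy)phenyl]octan-1-ol
Conditions: H2 (1 atm), 10% Pd/C, EtOAc, rt
Reagents that add atoms: none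
Why: Heterogeneous catalytic hydrogenation saturates the styrenic double bond of both isomers and should leave the aryl ethers, the MOM acetal and the primary alcohol alone.

Step 5
Reactants: 7 8-[3-methoxy-5-(methoxymethoxy)phenyl]octan-1-ol
Product: 8 8-[3-methoxy-5-(methoxymethoxy)phenyl]octanal
Conditions: TEMPO (cat.), PhI(OAc)2, CH2Cl2, rt
Reagents that add atoms: none
Why: TEMPO-catalysed oxoammonium oxidation of a primary alcohol stops at the aldehyde in anhydrous CH2Cl2 and is mild enough for the MOM acetal.

Step 6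
Reactants: 9 methyl 7-bromoheptanoate
Product: 10 methyl 7-[(1-phenyl-1H-tetrazol-5-yl)sulfanyl]heptanoate
Conditions: 1-phenyl-1H-tetrazole-5-thiol, K2CO3, acetone, reflux
Reagents that add atoms: 1-phenyl-1H-tetrazole-5-thiol, Sc1nnnn1-c1ccccc1
Why: SN2 S-alkylation of the soft tetrazolethiolate by the primary bromide should be much faster than any attack on the methyl ester.

Step 7
Reactants: 10 methyl 7-[(1-phenyl-1H-tetrazol-5-yl)sulfanyl]heptanoate
Product: 11 methyl 7-[(1-phenyl-1H-tetrazol-5-yl)sulfonyl]heptanoate
Conditions: 30% aq. H2O2, (NH4)6Mo7O24·4H2O (cat.), MeOH, 0 °C to rt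
Reagents that add atoms: hydrogen peroxide, OO
Why: (NH4)6Mo7O24-catalysed peroxide oxidation takes the sulfide through the sulfoxide to the sulfone without touching the ester.

Step 8
Reactants: 11 methyl 7-[(1-phenyl-1H-tetrazol-5-yl)sulfonyl]heptanoate; 8 8-[3-methoxy-5-(methoxymethoxy)phenyl]octanal
Product: 13 methyl (E)-15-[3-methoxy-5-(methoxymethoxy)phenyl]pentadec-7-enoate, via potassiated sulfone 12 (not isolated)
Conditions: KN(SiMe3)2, DME, −60 °C; then 8, −60 °C to rt; aq. NH4Cl
Reagents that add atoms: none
Why: Julia–Kocienski olefination, in which the potassium α-sulfonyl carbanion (the sulfone α-CH is far more acidic than the ester α-CH) adds to the aldehyde through an open transition state to the anti adduct and Smiles rearrangement with antiperiplanar loss of SO2 and tetrazololate should deliver the (E)-alkene, the only stereoelement of the target.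

Step 9
Reactants: 14 2,4-pentanedione; 13 methyl (E)-15-[3-methoxy-5-(methoxymethoxy)phenyl]pentadec-7-enoate
Product: 16 (E)-20-[3-methoxy-5-(methoxymethoxy)phenyl]icos-12-ene-2,4,6-trione, via dilithiated pentanedione 15 (not isolated)
Conditions: 14 (3 equiv), LiN(i-Pr)2 (6 equiv), THF, 0 °C; then 13, 0 °C to rt; cold 1 M HCl to pH 5
Reagents that add atoms: none
Why: Claisen-type C-acylation of the terminal carbanion of the β-diketone 1,3-dianion by the methyl ester, with excess dianion absorbing the acidic proton of the product, should give the 1,3,5-triketone whose C6 carbonyl is the former ester carbon.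

Step 10
Reactants: 16 (E)-20-[3-methoxy-5-(methoxymethoxy)phenyl]icos-12-ene-2,4,6-trione
Product: 18 (E)-21-[3-methoxy-5-(methoxymethoxy)phenyl]-3,5,7-trioxohenicos-13-enoic acid, via trilithiated triketone 17 (not isolated)
Conditions: LiN(i-Pr)2 (3.3 equiv), THF, 0 °C; CO2 (g), −78 to 0 °C; cold 1 M HCl to pH 3, Et2O, 0 °C; used at once
Reagents that add atoms: carbon dioxide, O=C=O
Why: Polyanion carboxylation, in which kinetic third deprotonation by the hindered amide at the terminal methyl (not at the more substituted C7 methylene) gives the trianion whose most basic terminal carbanion takes up CO2, and brief cold acidification frees the β-keto acid without loss of CO2 or of the MOM group.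

Step 11
Reactants: 18 (E)-21-[3-methoxy-5-(methoxymethoxy)phenyl]-3,5,7-trioxohenicos-13-enoic acid
Product: 20 2,4-dihydroxy-6-[(E)-14-[3-methoxy-5-(methoxymethoxy)phenyl]tetradec-6-en-1-yl]benzoic acid, via aldol carbinol 19 (not isolated)
Conditions: KH2PO4/K2HPO4 buffer (0.5 M, pH 7.5)/THF 1:1, N2, rt; then cold 1 M HCl to pH 3, EtOAc
Reagents that add atoms: none
Why: At pH 7.5 the acid is present as its carboxylate, and the C2 methylene, flanked by C1 and the C3 ketone, enolizes toward C3 and adds to the chain-bearing C7 ketone (intramolecular aldol) to give carbinol 19, which loses water by E1cB elimination and tautomerizes to the aromatic 2,4-dihydroxybenzoate. The closest known reaction type is the aldol cyclization of 3,5,7-triketo acids to β-resorcylic acids, the laboratory counterpart of ring formation by alkylresorcinol-type polyketide synthases. Ring B closes in a 6-(enolendo)-exo-trig mode, because the reacting C2=C3 enol double bond lies inside the forming ring and the C7 carbonyl oxygen outside it. No stereocentre results: the two sp3 centres of 19 are uncontrolled and are erased on aromatization, and the (E)-alkene is not touched. The step needs C2-to-C7 aldol closure to beat C6-to-C1 Claisen closure, aldol attack of the C8 methylene on C3, cyclodehydration to pyranones and loss of CO2. These are held back by the carboxylate being a poor acyl acceptor, by the double activation of C2 against the single activation of C8, by the absence of acid or dehydrating agent, and by the slow decarboxylation of the carboxylate form at room temperature.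

Step 12
Reactants: 20 2,4-dihydroxy-6-[(E)-14-[3-methoxy-5-(methoxymethoxy)phenyl]tetradec-6-en-1-yl]benzoic acid
Product: 22 5-[(E)-14-(3-hydroxy-5-methoxyphenyl)tetradec-6-en-1-yl]benzene-1,3-diol, via MOM-protected resorcinol 21 (not isolated)
Conditions: 1,4-dioxane/H2O 10:1, 95 °C; then MeOH (excess), conc. HCl (to ca. 1 M), 50 °C
Reagents that add atoms: none
Why: Thermal protodecarboxylation of the β-resorcylic acid (ipso protonation of the electron-rich ring, then loss of CO2) is followed in the same flask by acid-catalysed methanolysis of the MOM acetal, the acid stage also finishing any incomplete decarboxylation, while the isolated (E)-alkene should be inert to both.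

Compound list
1 | 3-hydroxy-5-methoxybenzaldehyde | COc1cc(O)cc(C=O)c1 | starting material
2 | 3-methoxy-5-(methoxymethoxy)benzaldehyde | COCOc1cc(OC)cc(C=O)c1 | intermediate
3 | 7-bromoheptan-1-ol | OCCCCCCCBr | starting material
4 | (7-hydroxyheptyl)triphenylphosphonium bromide | OCCCCCCC[P+](c1ccccc1)(c1ccccc1)c1ccccc1.[Br-] | intermediate
5 | sodium 7-(triphenylphosphoranylidene)heptan-1-olate (ylide alkoxide, not isolated) | [Na+].[O-]CCCCCCC=P(c1ccccc1)(c1ccccc1)c1ccccc1 | intermediate
6 | 8-[3-methoxy-5-(methoxymethoxy)phenyl]oct-7-en-1-ol (E/Z mixture) | COCOc1cc(OC)cc(C=CCCCCCCO)c1 | intermediate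
7 | 8-[3-methoxy-5-(methoxymethoxy)phenyl]octan-1-ol | COCOc1cc(OC)cc(CCCCCCCCO)c1 | intermediate
8 | 8-[3-methoxy-5-(methoxymethoxy)phenyl]octanal | COCOc1cc(OC)cc(CCCCCCCC=O)c1 | intermediate
9 | methyl 7-bromoheptanoate | COC(=O)CCCCCCBr | starting material
10 | methyl 7-[(1-phenyl-1H-tetrazol-5-yl)sulfanyl]heptanoate | COC(=O)CCCCCCSc1nnnn1-c1ccccc1 | intermediate
11 | methyl 7-[(1-phenyl-1H-tetrazol-5-yl)sulfonyl]heptanoate | COC(=O)CCCCCCS(=O)(=O)c1nnnn1-c1ccccc1 | intermediate
12 | potassium salt of sulfone 11 deprotonated at C7 (not isolated) | COC(=O)CCCCC[CH-]S(=O)(=O)c1nnnn1-c1ccccc1.[K+] | intermediate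
13 | methyl (E)-15-[3-methoxy-5-(methoxymethoxy)phenyl]pentadec-7-enoate | COCOc1cc(OC)cc(CCCCCCC/C=C/CCCCCC(=O)OC)c1 | intermediate
14 | 2,4-pentanedione | CC(=O)CC(C)=O | starting material
15 | 1,3-dilithio-2,4-pentanedione (dianion, not isolated) | [Li+].[Li+].[CH2-]C(=O)[CH-]C(C)=O | intermediate
16 | (E)-20-[3-methoxy-5-(methoxymethoxy)phenyl]icos-12-ene-2,4,6-trione | COCOc1cc(OC)cc(CCCCCCC/C=C/CCCCCC(=O)CC(=O)CC(C)=O)c1 | intermediate
17 | trilithium salt of triketone 16 deprotonated at C1, C3 and C5 (not isolated) | COCOc1cc(OC)cc(CCCCCCC/C=C/CCCCCC(=O)[CH-]C(=O)[CH-]C(=O)[CH2-])c1.[Li+].[Li+].[Li+] | intermediate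
18 | (E)-21-[3-methoxy-5-(methoxymethoxy)phenyl]-3,5,7-trioxohenicos-13-enoic acid | COCOc1cc(OC)cc(CCCCCCC/C=C/CCCCCC(=O)CC(=O)CC(=O)CC(=O)O)c1 | intermediate
19 | 2-hydroxy-2-[(E)-14-[3-methoxy-5-(methoxymethoxy)phenyl]tetradec-6-en-1-yl]-4,6-dioxocyclohexane-1-carboxylic acid (diastereomer mixture, not isolated) | COCOc1cc(OC)cc(CCCCCCC/C=C/CCCCCC2(O)CC(=O)CC(=O)C2C(=O)O)c1 | intermediate
20 | 2,4-dihydroxy-6-[(E)-14-[3-methoxy-5-(methoxymethoxy)phenyl]tetradec-6-en-1-yl]benzoic acid | COCOc1cc(OC)cc(CCCCCCC/C=C/CCCCCc2cc(O)cc(O)c2C(=O)O)c1 | intermediate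
21 | 5-[(E)-14-[3-methoxy-5-(methoxymethoxy)phenyl]tetradec-6-en-1-yl]benzene-1,3-diol (not isolated) | COCOc1cc(OC)cc(CCCCCCC/C=C/CCCCCc2cc(O)cc(O)c2)c1 | intermediate
22 | 5-[(E)-14-(3-hydroxy-5-methoxyphenyl)tetradec-6-en-1-yl]benzene-1,3-diol | COc1cc(O)cc(CCCCCCC/C=C/CCCCCc2cc(O)cc(O)c2)c1 | target

Total step count: 12. Longest linear sequence: 9 steps (steps 1, 3, 4, 5, 8, 9, 10, 11, 12; from 1 through 2, 6, 7, 8, 13, 16, 18 and 20 to 22).

Steps most likely to fail

Step 11. The closure may be outrun by loss of CO2 from the β-keto acid, by cyclodehydration toward pyranones, or it may stall through aggregation of the soap-like carboxylate, so that ring B does not form cleanly. The fallback brings ring B in intact instead of building it; it sets out from aldehyde 8 and comes back to the route at target 22. 3,5-Dihydroxybenzaldehyde would be protected with MOMCl and i-Pr2NEt as 3,5-bis(methoxymethoxy)benzaldehyde F1. 5-Bromopentan-1-ol and PPh3 would give (5-hydroxypentyl)triphenylphosphonium bromide F2. Wittig reaction of F2 (NaN(SiMe3)2, 2 equiv, THF) with F1 should give 6-[3,5-bis(methoxymethoxy)phenyl]hex-5-en-1-ol F3, and hydrogenation (H2, Pd/C) 6-[3,5-bis(methoxymethoxy)phenyl]hexan-1-ol F4. Mitsunobu reaction with 1-phenyl-1H-tetrazole-5-thiol (PPh3, DIAD) would give 5-({6-[3,5-bis(methoxymethoxy)phenyl]hexyl}sulfanyl)-1-phenyl-1H-tetrazole F5, and H2O2 with (NH4)6Mo7O24·4H2O the sulfone 5-({6-[3,5-bis(methoxymethoxy)phenyl]hexyl}sulfonyl)-1-phenyl-1H-tetrazole F6. Julia–Kocienski olefination of F6 with 8 (KN(SiMe3)2, DME, −60 °C) should give 1-[(E)-14-[3,5-bis(methoxymethoxy)phenyl]tetradec-8-en-1-yl]-3-methoxy-5-(methoxymethoxy)benzene F7, and HCl in MeOH would remove the three acetals to give 22.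

Step 10. The third deprotonation may take place at the C7 methylene of the triketone instead of the terminal methyl, so that the carboxyl enters at the wrong terminus, or CO2 may be lost again during the acidic work-up. The fallback delivers the carboxyl carbon with the nucleophile instead of with CO2; it sets out from ester 13 and comes back at 21. Methyl 3,5-dioxohexanoate, triply deprotonated with LiN(i-Pr)2 in THF, would be acylated at its terminal carbon by 13 to give methyl (E)-21-[3-methoxy-5-(methoxymethoxy)phenyl]-3,5,7-trioxohenicos-13-enoate F8. Mild base (K2CO3, MeOH, rt) should bring about the same C2-to-C7 aldol condensation to methyl 2,4-dihydroxy-6-[(E)-14-[3-methoxy-5-(methoxymethoxy)phenyl]tetradec-6-en-1-yl]benzoate F9. Hot aqueous-ethanolic KOH followed by acidification would saponify the hindered ester with loss of CO2 and give 21, which enters the acid stage of step 12.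

Step 9. Proton transfer from the enolizable ester, or from the acidic triketone as it forms, to the dianion may outrun C-acylation, so that ester is returned or condenses with itself. The fallback replaces acylation by aldol addition and oxidation; it sets out from ester 13 and comes back at triketone 16. i-Bu2AlH (CH2Cl2, −78 °C) would reduce 13 to (E)-15-[3-methoxy-5-(methoxymethoxy)phenyl]pentadec-7-enal F10. Addition of dianion 15 (THF, −78 °C) to the aldehyde, which is fast compared with proton transfer, should give racemic (E)-6-hydroxy-20-[3-methoxy-5-(methoxymethoxy)phenyl]icos-12-ene-2,4-dione F11. Dess–Martin periodinane (CH2Cl2, rt) would oxidize the carbinol to 16.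

Further compounds
F1 | step 11 | 3,5-bis(methoxymethoxy)benzaldehyde | COCOc1cc(C=O)cc(OCOC)c1
F2 | step 11 | (5-hydroxypentyl)triphenylphosphonium bromide | OCCCCC[P+](c1ccccc1)(c1ccccc1)c1ccccc1.[Br-]
F3 | step 11 | 6-[3,5-bis(methoxymethoxy)phenyl]hex-5-en-1-ol (E/Z mixture) | COCOc1cc(C=CCCCCO)cc(OCOC)c1
F4 | step 11 | 6-[3,5-bis(methoxymethoxy)phenyl]hexan-1-ol | COCOc1cc(CCCCCCO)cc(OCOC)c1
F5 | step 11 | 5-({6-[3,5-bis(methoxymethoxy)phenyl]hexyl}sulfanyl)-1-phenyl-1H-tetrazole | COCOc1cc(CCCCCCSc2nnnn2-c2ccccc2)cc(OCOC)c1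
F6 | step 11 | 5-({6-[3,5-bis(methoxymethoxy)phenyl]hexyl}sulfonyl)-1-phenyl-1H-tetrazole | COCOc1cc(CCCCCCS(=O)(=O)c2nnnn2-c2ccccc2)cc(OCOC)c1
F7 | step 11 | 1-[(E)-14-[3,5-bis(methoxymethoxy)phenyl]tetradec-8-en-1-yl]-3-methoxy-5-(methoxymethoxy)benzene | COCOc1cc(OC)cc(CCCCCCC/C=C/CCCCCc2cc(OCOC)cc(OCOC)c2)c1
F8 | step 10 | methyl (E)-21-[3-methoxy-5-(methoxymethoxy)phenyl]-3,5,7-trioxohenicos-13-enoate | COCOc1cc(OC)cc(CCCCCCC/C=C/CCCCCC(=O)CC(=O)CC(=O)CC(=O)OC)c1
F9 | step 10 | methyl 2,4-dihydroxy-6-[(E)-14-[3-methoxy-5-(methoxymethoxy)phenyl]tetradec-6-en-1-yl]benzoate | COCOc1cc(OC)cc(CCCCCCC/C=C/CCCCCc2cc(O)cc(O)c2C(=O)OC)c1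
F10 | step 9 | (E)-15-[3-methoxy-5-(methoxymethoxy)phenyl]pentadec-7-enal | COCOc1cc(OC)cc(CCCCCCC/C=C/CCCCCC=O)c1
F11 | step 9 | (E)-6-hydroxy-20-[3-methoxy-5-(methoxymethoxy)phenyl]icos-12-ene-2,4-dione (racemic) | COCOc1cc(OC)cc(CCCCCCC/C=C/CCCCCC(O)CC(=O)CC(C)=O)c1
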